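**Retrosynthetic overview**

1. The strategy rests on the 4'-hydroxyl of ring B standing para to C1'. Oxidising that phenol makes C3 the exocyclic carbon of a ring B para-quinone methide, and C4, the formyl carbon on ring A, can be delivered to it as an acyl anion equivalent.
2. Last skeletal bond: C3–C4, by carbene-catalysed intramolecular 1,6-acylation. This closes ring C, the only ring formed (rings A and B are bought as arenes), and sets C3.
3. Before that: O1–C2, by Mitsunobu etherification of a ring B 2-arylethanol with a ring A salicylaldehyde.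
4. Ring A piece: 5-bromo-2,4-dihydroxybenzaldehyde, 4-O-silylation, then Stille prenylation at the bromine-marked carbon (future C6). Ring B piece: 4-bromo-2,5-dimethoxybenzaldehyde, Baeyer–Villiger oxidation (CHO to 4'-OH), allyl protection, then Br/Li exchange and oxirane (which supplies C2 and C3).
5. Protecting groups: 7-O-triisopropylsilyl, removed last with buffered HF; 4'-O-allyl, removed with zerovalent palladium just before the oxidation.

Key step: step 8

Remark: C3 is read from the target SMILES as S (priorities C4 > C2 > C1' > H); quinone methide 14 is drawn as the less hindered E isomer (C2 syn to C6'–H), and either geometry would lead to the same constitution.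

**Route**

Step 1
Reactants: 1 5-bromo-2,4-dihydroxybenzaldehyde
Product: 2 5-bromo-2-hydroxy-4-(triisopropylsilyloxy)benzaldehyde
Conditions: TIPSCl (1.05 equiv), imidazole, DMF, 0 °C to rt
Reagents that add atoms: chlorotriisopropylsilane (TIPSCl), CC(C)[Si](Cl)(C(C)C)C(C)C
Why: Regioselective phenol O-silylation: the 2-hydroxyl is tied up in a hydrogen bond to the formyl group and is the less acidic one, so one equivalent of the bulky chlorosilane should silylate only the 4-hydroxyl.

Step 2
Reactants: 2 5-bromo-2-hydroxy-4-(triisopropylsilyloxy)benzaldehyde; 3 tributyl(3-methylbut-2-en-1-yl)stannane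
Product: 4 2-hydroxy-5-(3-methylbut-2-en-1-yl)-4-(triisopropylsilyloxy)benzaldehyde
Conditions: Pd(PPh3)4 (5 mol%), degassed DMF, 90 °C
Reagents that add atoms: none
Why: Stille cross-coupling: oxidative addition of zerovalent palladium into the aryl C–Br bond and transmetalation of the allylic stannane at its tin-bearing carbon should install the linear prenyl group under neutral, fluoride-free conditions that spare the phenol, the aldehyde and the aryl silyl ether.

Step 3
Reactants: 5 4-bromo-2,5-dimethoxybenzaldehyde
Product: 7 4-bromo-2,5-dimethoxyphenol, via aryl formate 6 (not isolated)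
Conditions: mCPBA, CH2Cl2, 0 °C to rt; then K2CO3, MeOH, rt
Reagents that add atoms: 3-chloroperoxybenzoic acid (mCPBA), O=C(OO)c1cccc(Cl)c1
Why: Baeyer–Villiger (Dakin-type) oxidation: the electron-rich aryl group with its ortho-methoxy substituent migrates in the Criegee intermediate to give the aryl formate, which methanolysis cleaves to the phenol.

Step 4
Reactants: 7 4-bromo-2,5-dimethoxyphenol
Product: 8 1-bromo-2,5-dimethoxy-4-(prop-2-en-1-yloxy)benzene
Conditions: allyl bromide, K2CO3, acetone, reflux
Reagents that add atoms: allyl bromide, C=CCBr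
Why: Williamson etherification of the phenoxide (SN2); the allyl ether tolerates the organolithium and Mitsunobu steps and can later be removed without base or fluoride.

Step 5
Reactants: 8 1-bromo-2,5-dimethoxy-4-(prop-2-en-1-yloxy)benzene; 9 oxirane
Product: 11 2-[2,5-dimethoxy-4-(prop-2-en-1-yloxy)phenyl]ethan-1-ol, via aryllithium 10 (not isolated)
Conditions: n-BuLi, THF, −78 °C; oxirane (3 equiv, THF solution), −78 to 0 °C; aq NH4Cl
Reagents that add atoms: none
Why: Bromine–lithium exchange is fast at −78 °C, and the aryllithium, stabilised by its ortho-methoxy group, opens oxirane at carbon to give the 2-arylethanol directly (epoxide opening by an organolithium).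

Step 6
Reactants: 4 2-hydroxy-5-(3-methylbut-2-en-1-yl)-4-(triisopropylsilyloxy)benzaldehyde; 11 2-[2,5-dimethoxy-4-(prop-2-en-1-yloxy)phenyl]ethan-1-ol
Product: 12 2-{2-[2,5-dimethoxy-4-(prop-2-en-1-yloxy)phenyl]ethoxy}-5-(3-methylbut-2-en-1-yl)-4-(triisopropylsilyloxy)benzaldehyde
Conditions: PPh3, DIAD, THF, 0 °C to rt
Reagents that add atoms: none
Why: Mitsunobu etherification: the primary alcohol is activated as its oxyphosphonium ion and displaced by the acidic ortho-formyl phenol to form O1–C2 under neutral conditions, avoiding the carbonate bases that could cleave the activated aryl silyl ether.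

Step 7
Reactants: 12 2-{2-[2,5-dimethoxy-4-(prop-2-en-1-yloxy)phenyl]ethoxy}-5-(3-methylbut-2-en-1-yl)-4-(triisopropylsilyloxy)benzaldehyde
Product: 13 2-[2-(4-hydroxy-2,5-dimethoxyphenyl)ethoxy]-5-(3-methylbut-2-en-1-yl)-4-(triisopropylsilyloxy)benzaldehyde
Conditions: Pd(PPh3)4 (5 mol%), morpholine, THF, rt
Reagents that add atoms: none
Why: Tsuji–Trost-type deallylation: zerovalent palladium ionises the aryl allyl ether to a π-allyl complex that morpholine captures, freeing the 4'-phenol without touching the C-prenyl group, the aldehyde or the silyl ether.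

Step 8
Reactants: 13 2-[2-(4-hydroxy-2,5-dimethoxyphenyl)ethoxy]-5-(3-methylbut-2-en-1-yl)-4-(triisopropylsilyloxy)benzaldehyde
Product: 15 (3S)-3-(4-hydroxy-2,5-dimethoxyphenyl)-6-(3-methylbut-2-en-1-yl)-7-(triisopropylsilyloxy)-2,3-dihydro-4H-chromen-4-one, via quinone methide 14 (not isolated)
Conditions: Ag2O (1.5 equiv), 4 Å sieves, toluene, 0 °C, dark; filter through Celite under argon into cis-2-(pentafluorophenyl)-5a,10b-dihydro-4H,6H-indeno[2,1-b][1,2,4]triazolo[4,3-d][1,4]oxazin-2-ium tetrafluoroborate (20 mol%, antipode that gives the 3S ketone), iPr2NEt (20 mol%), toluene, −20 to 0 °C; then AcOH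
Reagents that add atoms: none
Why: Proposed new method: Ag2O dehydrogenates the 4'-phenol of 13 to quinone methide 14, and after the silver is filtered off the triazolylidene adds to the ring A aldehyde, proton transfer gives the Breslow intermediate, its nucleophilic carbon (C4) attacks the exocyclic methide carbon (C3), ring B rearomatises to the 4'-phenoxide, and proton relay with loss of the carbene leaves the C4 ketone. The closest known reactions are the carbene-catalysed 1,6-addition of aldehydes to 2,6-di-tert-butyl para-quinone methides and the aminoindanol-triazolium intramolecular Stetter closure of salicylaldehyde-tethered Michael acceptors to 3-substituted chroman-4-ones; what is new is their combination on an unhindered, enolisable quinone methide made in the same operation. Ring C closes in a 6-exo-trig mode, the C3=C1' bond lying outside the new ring. C3, the only new stereocentre, is set by the catalyst: the fused aminoindanol backbone and the N-pentafluorophenyl group leave one face of the Breslow intermediate open to the methide carbon, and the precatalyst antipode that gives 3S is to be identified in a first run, both antipodes being available. The step needs acyl transfer to C3 to outrun tautomerisation of 14 to the styryl ether, oxidation of the Breslow intermediate by 14 and enolisation of the product at C3; the O1–C2 tether allows only the six-membered closure at the methide carbon, the 2'- and 5'-methoxy groups make 14 a weaker oxidant and a longer-lived electrophile, the 7-O-silyl group keeps the aldehyde electrophilic, and only a substoichiometric amine base is present at low temperature before the acetic acid quench. Silver must be removed first because Ag2O would convert the triazolium salt into a silver carbene complex.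

Step 9
Reactants: 15 (3S)-3-(4-hydroxy-2,5-dimethoxyphenyl)-6-(3-methylbut-2-en-1-yl)-7-(triisopropylsilyloxy)-2,3-dihydro-4H-chromen-4-one
Product: 16 (3S)-7-hydroxy-3-(4-hydroxy-2,5-dimethoxyphenyl)-6-(3-methylbut-2-en-1-yl)-2,3-dihydro-4H-chromen-4-one
Conditions: HF·pyridine, pyridine, THF, 0 °C to rt (polypropylene vessel)
Reagents that add atoms: none
Why: Fluoride-mediated Si–O cleavage of the aryl silyl ether, helped by the para-acyl phenoxide leaving group; the pyridine-buffered, weakly acidic medium should avoid enolisation at C3 (its hydrogen is α to the ketone and benzylic) and leave the prenyl group and both phenols intact.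

**Compound list**

1 | 5-bromo-2,4-dihydroxybenzaldehyde | O=Cc1cc(Br)c(O)cc1O | starting material
2 | 5-bromo-2-hydroxy-4-(triisopropylsilyloxy)benzaldehyde | O=Cc1cc(Br)c(O[Si](C(C)C)(C(C)C)C(C)C)cc1O | intermediate
3 | tributyl(3-methylbut-2-en-1-yl)stannane | CC(C)=CC[Sn](CCCC)(CCCC)CCCC | starting material
4 | 2-hydroxy-5-(3-methylbut-2-en-1-yl)-4-(triisopropylsilyloxy)benzaldehyde | O=Cc1cc(CC=C(C)C)c(O[Si](C(C)C)(C(C)C)C(C)C)cc1O | intermediate
5 | 4-bromo-2,5-dimethoxybenzaldehyde | COc1cc(C=O)c(OC)cc1Br | starting material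
6 | 4-bromo-2,5-dimethoxyphenyl formate | COc1cc(OC=O)c(OC)cc1Br | intermediate
7 | 4-bromo-2,5-dimethoxyphenol | COc1cc(O)c(OC)cc1Br | intermediate
8 | 1-bromo-2,5-dimethoxy-4-(prop-2-en-1-yloxy)benzene | C=CCOc1cc(OC)c(Br)cc1OC | intermediate
9 | oxirane | C1CO1 | starting material
10 | [2,5-dimethoxy-4-(prop-2-en-1-yloxy)phenyl]lithium | [Li]c1cc(OC)c(OCC=C)cc1OC | intermediate
11 | 2-[2,5-dimethoxy-4-(prop-2-en-1-yloxy)phenyl]ethan-1-ol | OCCc1cc(OC)c(OCC=C)cc1OC | intermediate
12 | 2-{2-[2,5-dimethoxy-4-(prop-2-en-1-yloxy)phenyl]ethoxy}-5-(3-methylbut-2-en-1-yl)-4-(triisopropylsilyloxy)benzaldehyde | O=Cc1cc(CC=C(C)C)c(O[Si](C(C)C)(C(C)C)C(C)C)cc1OCCc1cc(OC)c(OCC=C)cc1OC | intermediate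
13 | 2-[2-(4-hydroxy-2,5-dimethoxyphenyl)ethoxy]-5-(3-methylbut-2-en-1-yl)-4-(triisopropylsilyloxy)benzaldehyde | O=Cc1cc(CC=C(C)C)c(O[Si](C(C)C)(C(C)C)C(C)C)cc1OCCc1cc(OC)c(O)cc1OC | intermediate
14 | 2-{[(2E)-2-(2,5-dimethoxy-4-oxocyclohexa-2,5-dien-1-ylidene)ethyl]oxy}-5-(3-methylbut-2-en-1-yl)-4-(triisopropylsilyloxy)benzaldehyde | COC1=C/C(=C\COc2cc(O[Si](C(C)C)(C(C)C)C(C)C)c(CC=C(C)C)cc2C=O)C(OC)=CC1=O | intermediate
15 | (3S)-3-(4-hydroxy-2,5-dimethoxyphenyl)-6-(3-methylbut-2-en-1-yl)-7-(triisopropylsilyloxy)-2,3-dihydro-4H-chromen-4-one | COc1cc([C@H]2COc3cc(O[Si](C(C)C)(C(C)C)C(C)C)c(CC=C(C)C)cc3C2=O)c(OC)cc1O | intermediate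
16 | (3S)-7-hydroxy-3-(4-hydroxy-2,5-dimethoxyphenyl)-6-(3-methylbut-2-en-1-yl)-2,3-dihydro-4H-chromen-4-one | COc1cc([C@H]2COc3cc(O)c(CC=C(C)C)cc3C2=O)c(OC)cc1O | target

**Step count and risks**

Total steps: 9. Longest linear sequence: 7 steps (from 5 through steps 3, 4, 5, 6, 7, 8 and 9 to 16).

Steps most likely to fail:

1. Step 8 (proposed new method). The Breslow intermediate may be oxidised by the quinone methide (hydride or electron transfer) instead of adding to it. The quinone methide may tautomerise to the styryl ether or dimerise through its phenoxyl radical before it is intercepted. Facial discrimination, or configurational integrity at C3 under the basic conditions, may be insufficient.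

   Fallback by known isoflavone chemistry, setting out from 4 and 8 and coming back at 15:
   - Aldehyde 4 would be treated with MeMgBr (THF, −78 to 0 °C) to give the carbinol 1-[2-hydroxy-5-(3-methylbut-2-en-1-yl)-4-(triisopropylsilyloxy)phenyl]ethan-1-ol F1, and MnO2 (CH2Cl2) would oxidise it to the acetophenone F2.
   - N,N-Dimethylformamide dimethyl acetal (toluene, 80 °C) should give the enaminone F3, which I2 and pyridine in CHCl3 close to the 3-iodochromone F4.
   - Bromide 8 would give, by Br/Li exchange, B(OiPr)3 and aqueous work-up, the boronic acid F5.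
   - Suzuki–Miyaura coupling of F4 with F5 (Pd(dppf)Cl2, K3PO4, dioxane with a little water, 60 °C) should give the isoflavone F6.
   - Asymmetric transfer hydrogenation with dynamic kinetic resolution (RuCl(p-cymene)[(S,S)-TsDPEN], HCO2H/Et3N, EtOAc, 40 °C) reduces C2=C3 and C4=O and is expected, by analogy with aryl ketone reductions, to give the cis-(3S,4S)-isoflavan-4-ol F7.
   - Dess–Martin periodinane (CH2Cl2, 0 °C) reoxidises C4 to the (3S)-isoflavanone 4'-allyl ether F8.
   - Pd(PPh3)4 with sodium 4-methylbenzenesulfinate (THF/MeOH, rt) frees the 4'-phenol to give 15.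

2. Step 2. Allylic transposition at the transmetalation stage would deliver the 1,1-dimethylallyl isomer, and slow coupling at the bromide flanked by the bulky silyloxy group would lead to protodebromination.

   Fallback, setting out from 2 and coming back at 4: Stille coupling of 2 with allyltributylstannane (Pd(PPh3)4, DMF, 90 °C) uses a smaller, symmetrical allyl group and should give 5-allyl-2-hydroxy-4-(triisopropylsilyloxy)benzaldehyde F9. Olefin cross-metathesis of F9 with excess 2-methylbut-2-ene (second-generation Grubbs catalyst, CH2Cl2, 40 °C) then builds the prenyl terminus and gives 4.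

3. Step 6. β-Elimination of the activated 2-arylethanol to the styrene, together with slow attack by the hydrogen-bonded ortho-formyl phenol, would let the betaine be consumed by alkylation of the hydrazide.

   Fallback, setting out from 11 and coming back at 12: Appel iodination of 11 (I2, PPh3, imidazole, CH2Cl2, 0 °C) should give the iodide 1-(2-iodoethyl)-2,5-dimethoxy-4-(prop-2-en-1-yloxy)benzene F10. Williamson alkylation of phenol 4 with F10 (K2CO3, dry acetone, 50 °C) then forms O1–C2 by direct SN2 displacement and gives 12.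

Further compounds
F1 | step 8 | 1-[2-hydroxy-5-(3-methylbut-2-en-1-yl)-4-(triisopropylsilyloxy)phenyl]ethan-1-ol (racemic) | CC(O)c1cc(CC=C(C)C)c(O[Si](C(C)C)(C(C)C)C(C)C)cc1O
F2 | step 8 | 1-[2-hydroxy-5-(3-methylbut-2-en-1-yl)-4-(triisopropylsilyloxy)phenyl]ethan-1-one | CC(=O)c1cc(CC=C(C)C)c(O[Si](C(C)C)(C(C)C)C(C)C)cc1O
F3 | step 8 | (2E)-3-(dimethylamino)-1-[2-hydroxy-5-(3-methylbut-2-en-1-yl)-4-(triisopropylsilyloxy)phenyl]prop-2-en-1-one | CN(C)/C=C/C(=O)c1cc(CC=C(C)C)c(O[Si](C(C)C)(C(C)C)C(C)C)cc1O
F4 | step 8 | 3-iodo-6-(3-methylbut-2-en-1-yl)-7-(triisopropylsilyloxy)-4H-chromen-4-one | O=c1c(I)coc2cc(O[Si](C(C)C)(C(C)C)C(C)C)c(CC=C(C)C)cc12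
F5 | step 8 | [2,5-dimethoxy-4-(prop-2-en-1-yloxy)phenyl]boronic acid | OB(O)c1cc(OC)c(OCC=C)cc1OC
F6 | step 8 | 3-[2,5-dimethoxy-4-(prop-2-en-1-yloxy)phenyl]-6-(3-methylbut-2-en-1-yl)-7-(triisopropylsilyloxy)-4H-chromen-4-one | O=c1c(-c2cc(OC)c(OCC=C)cc2OC)coc2cc(O[Si](C(C)C)(C(C)C)C(C)C)c(CC=C(C)C)cc12
F7 | step 8 | (3S,4S)-3-[2,5-dimethoxy-4-(prop-2-en-1-yloxy)phenyl]-6-(3-methylbut-2-en-1-yl)-7-(triisopropylsilyloxy)-3,4-dihydro-2H-chromen-4-ol (cis) | C=CCOc1cc(OC)c([C@H]2COc3cc(O[Si](C(C)C)(C(C)C)C(C)C)c(CC=C(C)C)cc3[C@H]2O)cc1OC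
F8 | step 8 | (3S)-3-[2,5-dimethoxy-4-(prop-2-en-1-yloxy)phenyl]-6-(3-methylbut-2-en-1-yl)-7-(triisopropylsilyloxy)-2,3-dihydro-4H-chromen-4-one | C=CCOc1cc(OC)c([C@H]2COc3cc(O[Si](C(C)C)(C(C)C)C(C)C)c(CC=C(C)C)cc3C2=O)cc1OC
F9 | step 2 | 2-hydroxy-5-(prop-2-en-1-yl)-4-(triisopropylsilyloxy)benzaldehyde | C=CCc1cc(C=O)c(O)cc1O[Si](C(C)C)(C(C)C)C(C)C
F10 | step 6 | 1-(2-iodoethyl)-2,5-dimethoxy-4-(prop-2-en-1-yloxy)benzene | C=CCOc1cc(OC)c(CCI)cc1OC
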